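The target is cut at the aldol bond into a chroman aldehyde and an (S)-dihydrobenzofuranyl methyl ketone. The chroman rests on the dihydropyran ring: C2, an ether carbon with two methyl groups, is a tertiary α-oxy radical site, and C3–C4 is a bare ethano bridge to ring carbon C4a. A decarboxylative radical (4+2) annulation exploits this. The C2 radical from the N-hydroxyphthalimide ester of 2-(4-formylphenoxy)-2-methylpropanoic acid adds to acrylic acid (C2–C3), and the adduct radical closes onto the arene (C4–C4a) in one operation, twice uniting carbons of like polarity. The C4 carboxyl group is then removed.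

Key step: step 2

Assumption: 2-(4-formylphenoxy)-2-methylpropanoic acid and 1-(5-bromo-2,4-dihydroxyphenyl)ethan-1-one are taken as catalogue compounds, and the (S,S)-bisphosphoramide is taken to direct an enol silane to the Si face of an aromatic aldehyde (the (R,R)-antipode being Re-selective).

Step 1
Reactants: 1 2-(4-formylphenoxy)-2-methylpropanoic acid
Product: 2 1,3-dioxo-1,3-dihydro-2H-isoindol-2-yl 2-(4-formylphenoxy)-2-methylpropanoate
Conditions: N-hydroxyphthalimide (1.1 equiv), N,N'-diisopropylcarbodiimide (1.1 equiv), DMAP (0.1 equiv), CH2Cl2, 0 °C to rt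
Reagents that add atoms: N-hydroxyphthalimide, ON1C(=O)c2ccccc2C1=O
Why: Steglich-type esterification, in which the carbodiimide activates the hindered tertiary acid and DMAP relays the acyl group to N-hydroxyphthalimide, while the aryl aldehyde meets no nucleophile and is left alone.

Step 2
Reactants: 2 1,3-dioxo-1,3-dihydro-2H-isoindol-2-yl 2-(4-formylphenoxy)-2-methylpropanoate, 3 acrylic acid (prop-2-enoic acid)
Product: 4 (±)-6-formyl-2,2-dimethyl-3,4-dihydro-2H-chromene-4-carboxylic acid
Conditions: Ir(ppy)3 (fac-tris(2-phenylpyridinato)iridium, 1 mol%), acrylic acid (3 equiv), degassed MeCN (0.05 M), 450 nm LEDs, rt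
Reagents that add atoms: none
Why: Single-electron reduction of the N-acyloxyphthalimide by photoexcited Ir(ppy)3 releases CO2, phthalimide anion and the nucleophilic tertiary α-aryloxy radical at C2, which adds to the CH2 terminus of acrylic acid (C2–C3 bond); the resulting electrophilic α-carboxyalkyl radical at C4 closes onto the ring carbon ortho to the ether oxygen (C4–C4a bond), and the cyclohexadienyl radical is oxidised by the tetravalent iridium form of the catalyst and deprotonated by phthalimide anion, so the step is redox-neutral. The closest known reaction type is the photoredox radical (4+2) annulation of N-(acyloxy)phthalimides of aryloxyalkanoic acids with electron-poor alkenes (Giese addition followed by homolytic aromatic substitution). The six-membered ring closes in a 6-exo-trig mode with respect to the C4a=C5 aromatic bond. The only new stereocentre, C4, forms without control as a racemate and is deleted in step 3. The step needs addition to win over oxidation of the C2 radical, and ortho closure to win over chain growth and ipso attack: the excess of a fast acceptor at low substrate concentration should secure the first, the polarity match between the electrophilic C4 radical and the oxygen-activated ortho carbon the second, and the para-substituted ring makes both ortho positions equivalent, so only one regioisomer can form.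

Step 3
Reactants: 4 (±)-6-formyl-2,2-dimethyl-3,4-dihydro-2H-chromene-4-carboxylic acid
Product: 5 2,2-dimethyl-3,4-dihydro-2H-chromene-6-carbaldehyde
Conditions: 9-mesityl-10-phenylacridinium tetrafluoroborate (5 mol%), PhSSPh (10 mol%), iPr2NEt (20 mol%), CF3CH2OH, 450 nm LEDs, rt
Reagents that add atoms: none
Why: Photoredox hydrodecarboxylation, in which the excited acridinium oxidises the carboxylate, loss of CO2 leaves the benzylic C4 radical and hydrogen-atom transfer from the thiol co-catalyst gives the CH2 group and erases the C4 stereocentre, while the aryl aldehyde is not addressed by these reagents.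

Step 4
Reactants: 6 1-(5-bromo-2,4-dihydroxyphenyl)ethan-1-one
Product: 7 4-acetyl-6-bromo-1,3-phenylene bis(2,2-dimethylpropanoate)
Conditions: PivCl (2.5 equiv), Et3N (3 equiv), DMAP (0.1 equiv), CH2Cl2, 0 °C to rt
Reagents that add atoms: pivaloyl chloride, CC(C)(C)C(=O)Cl
Why: DMAP-catalysed acylation masks both phenols as base-labile pivalates, which are electron-poor enough to shield the ring from the oxidant of step 6 and hindered enough to survive its pH.

Step 5
Reactants: 7 4-acetyl-6-bromo-1,3-phenylene bis(2,2-dimethylpropanoate), 8 tributyl(3-methylbut-2-en-1-yl)stannane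
Product: 9 4-acetyl-6-(3-methylbut-2-en-1-yl)-1,3-phenylene bis(2,2-dimethylpropanoate)
Conditions: Pd(PPh3)4 (5 mol%), DMF, 100 °C
Reagents that add atoms: none
Why: Stille coupling, in which oxidative addition of zerovalent palladium into the aryl bromide, transfer of the prenyl group from its tin-bearing carbon and reductive elimination should give the linear prenyl arene, with ketone and pivalates inert under these neutral conditions.

Step 6
Reactants: 9 4-acetyl-6-(3-methylbut-2-en-1-yl)-1,3-phenylene bis(2,2-dimethylpropanoate)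
Product: 10 4-acetyl-6-{[(2R)-3,3-dimethyloxiran-2-yl]methyl}-1,3-phenylene bis(2,2-dimethylpropanoate)
Conditions: D-fructose-derived ketone catalyst (1,2:4,5-di-O-isopropylidene-β-D-erythro-2,3-hexodiulo-2,6-pyranose, 30 mol%), Oxone (2KHSO5·KHSO4·K2SO4), K2CO3, Bu4NHSO4 (cat.), MeCN/CH2(OMe)2/aq Na2B4O7 buffer (pH 10.5), 0 °C
Reagents that add atoms: Oxone (active oxidant potassium peroxymonosulfate), [K+].[O-]S(=O)(=O)OO
Why: Shi epoxidation, in which the chiral dioxirane transfers oxygen to the trisubstituted alkene through a spiro transition state with the olefinic hydrogen next to the dioxolane of the catalyst, which for 2-methylalk-2-enes should deliver the (R)-epoxide, while the buffered pH protects the catalyst and the pivalates keep the phenols away from the oxidant.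

Step 7
Reactants: 10 4-acetyl-6-{[(2R)-3,3-dimethyloxiran-2-yl]methyl}-1,3-phenylene bis(2,2-dimethylpropanoate)
Product: 12 1-[(2S)-6-hydroxy-2-(2-hydroxypropan-2-yl)-2,3-dihydro-1-benzofuran-5-yl]ethan-1-one, via diphenol epoxide 11 (not isolated)
Conditions: K2CO3 (3 equiv), MeOH, rt to 40 °C; aq NH4Cl
Reagents that add atoms: none
Why: Base-mediated methanolysis of both pivalates frees the phenoxide ortho to the side chain, which opens the epoxide by 5-exo-tet SN2 attack at the secondary carbon with inversion and so turns the (R)-epoxide into the (S)-configured dihydrobenzofuran; the other phenol is para to the side chain and cannot reach it.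

Step 8
Reactants: 12 1-[(2S)-6-hydroxy-2-(2-hydroxypropan-2-yl)-2,3-dihydro-1-benzofuran-5-yl]ethan-1-one
Product: 13 trimethyl({(2S)-2-[2-(trimethylsilyloxy)propan-2-yl]-5-[1-(trimethylsilyloxy)ethenyl]-2,3-dihydro-1-benzofuran-6-yl}oxy)silane
Conditions: TMSOTf (3.6 equiv), Et3N (5 equiv), CH2Cl2, 0 °C; pentane, filtration, used without chromatography
Reagents that add atoms: trimethylsilyl trifluoromethanesulfonate, C[Si](C)(C)OS(=O)(=O)C(F)(F)F
Why: Soft enolisation and silylation converts the aryl methyl ketone into its enol silane and caps the phenol and the tertiary alcohol as TMS ethers in the same operation, so no separate protecting-group steps are needed and the stereocentre is not involved.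

Step 9
Reactants: 13 trimethyl({(2S)-2-[2-(trimethylsilyloxy)propan-2-yl]-5-[1-(trimethylsilyloxy)ethenyl]-2,3-dihydro-1-benzofuran-6-yl}oxy)silane, 5 2,2-dimethyl-3,4-dihydro-2H-chromene-6-carbaldehyde
Product: 15 (3S)-3-(2,2-dimethyl-3,4-dihydro-2H-chromen-6-yl)-3-hydroxy-1-[(2S)-6-hydroxy-2-(2-hydroxypropan-2-yl)-2,3-dihydro-1-benzofuran-5-yl]propan-1-one, via trichlorosilyl aldolate 14 (not isolated)
Conditions: SiCl4 (1.5 equiv), (S,S)-bisphosphoramide (5 mol%; two (S)-N,N'-dimethyl-1,1'-binaphthyl-2,2'-diamine phosphoramide units linked through N,N'-dimethylpentane-1,5-diamine), iPr2NEt (10 mol%), CH2Cl2, −78 °C; then sat. aq KF/1 M KH2PO4, THF, 0 °C to rt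
Reagents that add atoms: none
Why: Mukaiyama aldol addition under Lewis-base activation of SiCl4, in which the chiral bisphosphoramide turns SiCl4 into a cationic chlorosilicon Lewis acid that binds aldehyde 5 and exposes its Si face to enol silane 13, setting the (S)-carbinol centre of 14 (the dihydrobenzofuran centre is remote and untouched), after which buffered fluoride removes the SiCl3 group and both TMS ethers without acid or strong base, so the para-alkoxybenzylic β-hydroxy ketone should not dehydrate.

Compound list

1 | 2-(4-formylphenoxy)-2-methylpropanoic acid | CC(C)(Oc1ccc(C=O)cc1)C(=O)O | starting material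
2 | 1,3-dioxo-1,3-dihydro-2H-isoindol-2-yl 2-(4-formylphenoxy)-2-methylpropanoate | CC(C)(Oc1ccc(C=O)cc1)C(=O)ON1C(=O)c2ccccc2C1=O | intermediate
3 | acrylic acid | C=CC(=O)O | starting material
4 | (±)-6-formyl-2,2-dimethyl-3,4-dihydro-2H-chromene-4-carboxylic acid | CC1(C)CC(C(=O)O)c2cc(C=O)ccc2O1 | intermediate
5 | 2,2-dimethyl-3,4-dihydro-2H-chromene-6-carbaldehyde | CC1(C)CCc2cc(C=O)ccc2O1 | intermediate
6 | 1-(5-bromo-2,4-dihydroxyphenyl)ethan-1-one | CC(=O)c1cc(Br)c(O)cc1O | starting material
7 | 4-acetyl-6-bromo-1,3-phenylene bis(2,2-dimethylpropanoate) | CC(=O)c1cc(Br)c(OC(=O)C(C)(C)C)cc1OC(=O)C(C)(C)C | intermediate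
8 | tributyl(3-methylbut-2-en-1-yl)stannane | CC(C)=CC[Sn](CCCC)(CCCC)CCCC | starting material
9 | 4-acetyl-6-(3-methylbut-2-en-1-yl)-1,3-phenylene bis(2,2-dimethylpropanoate) | CC(=O)c1cc(CC=C(C)C)c(OC(=O)C(C)(C)C)cc1OC(=O)C(C)(C)C | intermediate
10 | 4-acetyl-6-{[(2R)-3,3-dimethyloxiran-2-yl]methyl}-1,3-phenylene bis(2,2-dimethylpropanoate) | CC(=O)c1cc(C[C@H]2OC2(C)C)c(OC(=O)C(C)(C)C)cc1OC(=O)C(C)(C)C | intermediate
11 | 1-(5-{[(2R)-3,3-dimethyloxiran-2-yl]methyl}-2,4-dihydroxyphenyl)ethan-1-one (diphenol epoxide, not isolated) | CC(=O)c1cc(C[C@H]2OC2(C)C)c(O)cc1O | intermediate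
12 | 1-[(2S)-6-hydroxy-2-(2-hydroxypropan-2-yl)-2,3-dihydro-1-benzofuran-5-yl]ethan-1-one | CC(=O)c1cc2c(cc1O)O[C@H](C(C)(C)O)C2 | intermediate
13 | trimethyl({(2S)-2-[2-(trimethylsilyloxy)propan-2-yl]-5-[1-(trimethylsilyloxy)ethenyl]-2,3-dihydro-1-benzofuran-6-yl}oxy)silane | C=C(O[Si](C)(C)C)c1cc2c(cc1O[Si](C)(C)C)O[C@H](C(C)(C)O[Si](C)(C)C)C2 | intermediate
14 | (3S)-3-(2,2-dimethylchroman-6-yl)-3-(trichlorosilyloxy)-1-{(2S)-6-(trimethylsilyloxy)-2-[2-(trimethylsilyloxy)propan-2-yl]-2,3-dihydro-1-benzofuran-5-yl}propan-1-one (trichlorosilyl aldolate, not isolated) | CC1(C)CCc2cc([C@@H](O[Si](Cl)(Cl)Cl)CC(=O)c3cc4c(cc3O[Si](C)(C)C)O[C@H](C(C)(C)O[Si](C)(C)C)C4)ccc2O1 | intermediate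
15 | (3S)-3-(2,2-dimethyl-3,4-dihydro-2H-chromen-6-yl)-3-hydroxy-1-[(2S)-6-hydroxy-2-(2-hydroxypropan-2-yl)-2,3-dihydro-1-benzofuran-5-yl]propan-1-one | CC1(C)CCc2cc([C@@H](O)CC(=O)c3cc4c(cc3O)O[C@H](C(C)(C)O)C4)ccc2O1 | target

Total step count: 9. Longest linear sequence: 6 steps (steps 4 to 9, from compound 6); the chroman branch (steps 1 to 3) joins at step 9.

Steps most likely to fail

Step 2. The tertiary C2 radical may be oxidised before it adds, and chain growth of acrylic acid or ipso attack with aryl migration may outrun the ortho ring closure onto the formyl-bearing ring. The fallback gives up the radical annulation and builds the same aldehyde by classical pyran chemistry. It sets out from none of the numbered compounds (commercial 4-hydroxybenzaldehyde replaces compound 1) and comes back to the route at compound 5. 4-Hydroxybenzaldehyde is alkylated with 3-chloro-3-methylbut-1-yne (K2CO3, KI, CuI cat., acetone, 60 °C) to 4-[(2-methylbut-3-yn-2-yl)oxy]benzaldehyde F1. Heating in N,N-diethylaniline at 190 °C (aromatic propargyl Claisen rearrangement, 1,5-hydrogen shift, 6π oxa-electrocyclisation) should give 2,2-dimethyl-2H-chromene-6-carbaldehyde F2. Hydrogenation (H2, 1 atm, Pd/C, EtOAc, stopped after one equivalent) saturates the C3=C4 bond to give compound 5.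

Step 9. Facial selectivity may be poor or reversed with this electron-rich aldehyde, the aryl silyl ether may be lost before the addition, and the benzylic aldolate may ionise or dehydrate during the quench. The fallback sets out from compound 12 (with compound 5) and comes back at compound 15, setting the carbinol centre by asymmetric epoxidation of a chalcone. The phenol of 12 is allylated (allyl bromide, K2CO3, acetone) to 1-[(2S)-2-(2-hydroxypropan-2-yl)-6-(prop-2-en-1-yloxy)-2,3-dihydro-1-benzofuran-5-yl]ethan-1-one F3. Claisen–Schmidt condensation with 5 (KOH, EtOH, rt) gives the (E)-chalcone F4. Juliá–Colonna epoxidation (poly-D-leucine, urea–H2O2, DBU, THF) should give the (2S,3R)-epoxy ketone F5. Reductive opening of the Cα–O bond (PhSeNa from PhSeSePh and NaBH4, AcOH, EtOH, 0 °C) retains the β-configuration and gives the allyl-protected (3S)-β-hydroxy ketone F6. Deallylation (Pd(PPh3)4, morpholine, THF, rt) gives compound 15.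

Step 3. The excited acridinium may oxidise the alkoxyaryl aldehyde ring in competition with the carboxylate, and turnover may stall. The fallback sets out from compound 4 and comes back at compound 5, replacing oxidative by reductive decarboxylation. Acid 4 is converted (N-hydroxyphthalimide, N,N'-diisopropylcarbodiimide, DMAP, CH2Cl2) into its N-hydroxyphthalimide ester F7. Irradiation with Ru(bpy)3Cl2 (1 mol%), Hantzsch ester and t-BuSH in CH2Cl2 under blue light fragments it reductively, and the thiol caps the C4 radical with hydrogen to give compound 5.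

Further compounds

F1 | step 2 | 4-[(2-methylbut-3-yn-2-yl)oxy]benzaldehyde | C#CC(C)(C)Oc1ccc(C=O)cc1
F2 | step 2 | 2,2-dimethyl-2H-chromene-6-carbaldehyde | CC1(C)C=Cc2cc(C=O)ccc2O1
F3 | step 9 | 1-[(2S)-2-(2-hydroxypropan-2-yl)-6-(prop-2-en-1-yloxy)-2,3-dihydro-1-benzofuran-5-yl]ethan-1-one | CC(=O)c1cc2c(cc1OCC=C)O[C@H](C(C)(C)O)C2
F4 | step 9 | (2E)-3-(2,2-dimethylchroman-6-yl)-1-[(2S)-2-(2-hydroxypropan-2-yl)-6-(prop-2-en-1-yloxy)-2,3-dihydro-1-benzofuran-5-yl]prop-2-en-1-one | CC1(C)CCc2cc(/C=C/C(=O)c3cc4c(cc3OCC=C)O[C@H](C(C)(C)O)C4)ccc2O1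
F5 | step 9 | [(2S,3R)-3-(2,2-dimethylchroman-6-yl)oxiran-2-yl][(2S)-2-(2-hydroxypropan-2-yl)-6-(prop-2-en-1-yloxy)-2,3-dihydro-1-benzofuran-5-yl]methanone | CC1(C)CCc2cc([C@H]3O[C@@H]3C(=O)c3cc4c(cc3OCC=C)O[C@H](C(C)(C)O)C4)ccc2O1
F6 | step 9 | (3S)-3-(2,2-dimethylchroman-6-yl)-3-hydroxy-1-[(2S)-2-(2-hydroxypropan-2-yl)-6-(prop-2-en-1-yloxy)-2,3-dihydro-1-benzofuran-5-yl]propan-1-one | CC1(C)CCc2cc([C@@H](O)CC(=O)c3cc4c(cc3OCC=C)O[C@H](C(C)(C)O)C4)ccc2O1
F7 | step 3 | 1,3-dioxo-1,3-dihydro-2H-isoindol-2-yl (±)-6-formyl-2,2-dimethyl-3,4-dihydro-2H-chromene-4-carboxylate | CC1(C)CC(C(=O)ON3C(=O)c4ccccc4C3=O)c2cc(C=O)ccc2O1
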